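## Structural features

The target is a flavan: an aromatic ring A fused to a dihydropyran ring C, with a 4-hydroxyphenyl ring B on C2. Ring A is a fully differentiated phloroglucinol unit: O1 on C8a, a free hydroxyl on C5, a methoxy group on C7 and a prenyl group on C8 between O1 and the methoxy group. C6 is its only unsubstituted carbon. The two stereocentres, C2 (S) and C4 (R), are 1,3-related across the C3 methylene and are trans, so the aryl group is equatorial and the hydroxyl axial in the half-chair of ring C. The C4 hydroxyl is a benzylic alcohol ortho and para to three oxygen donors and peri to the free 5-OH. It ionises with acid and, once O5 is a phenoxide, by loss through an o-quinone methide. The C2–O1 bond is a benzylic ether that can open when ring B is a free phenol(ate), and the prenyl alkene is acid-sensitive and rules out hydrogenolysis. The real difficulty is to set absolute configuration and the trans 1,3-relationship at two labile benzylic C–O centres while telling three phenolic oxygens apart and placing the prenyl group at C8. The key step uses the fact that C2 is an aldehyde-level carbon between O1 and ring B, C3 is a plain methylene, and C4 is a cation-stabilising position (para to the C7 methoxy group, ortho to O1 and O5). Ring C therefore maps onto a phenol, an aldehyde, a vinyl group and one molecule of water.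

## Logic of the disconnections

**15 back to 14.** The O–acetyl bond on ring B and the O–silyl bond on O5 are cut. The free phenols are what make 15 fragile, so they are unmasked only at the end. The gain is that every earlier intermediate has a single free hydroxyl, at C4. The forward step must be non-acidic, cold and short, so that neither C4–O nor C2–O1 ionises.

**14 back to 12 and 13.** The C8–CH2 aryl–allyl bond is cut. A prenyl alkene present earlier would compete as a π-nucleophile for the oxocarbenium ion and would cyclise onto O1 under acid. A bromine at C8 instead blocks that position and makes ring A slightly less electron-rich. The forward step must couple at a bromide flanked by two oxygens, give the linear allyl isomer, and stay neutral.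

**12 back to 7 and 8.** Three bonds are cut: O1–C2, C2–C3 and C4–O, the last oxygen returning as the water set free when O1–C2 forms. This removes ring C and both stereocentres at once and leaves two simple arenes, so the route is convergent. The forward step needs control of the face of the oxocarbenium carbon by a chiral counter-anion and axial capture of the C4 cation. It also needs a ring A that neither attacks the aldehyde through C6 nor feeds side reactions of the cation. For this reason O5 carries a silyl group (no carbonyl peri to C4) and ring B an acetate (a C2 cation is not stabilised).

**7 back to 4 and 5.** The exocyclic C=C bond (C4=C3 of the later flavan) is cut. The aldehyde is the stable carrier of C4, and the polymerisable vinylphenol is made only immediately before use. The ylide must tolerate one free phenol and an aryl silyl ether.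

**4 back to 3.** The O–Si bond is cut. The two phenols must be told apart because the one next to bromine becomes O1. The forward step relies on the other hydroxyl being the less hindered and the one not held in the hydrogen bond to the formyl group.

**3 back to 2.** The C–Br bond is cut. Compound 2 is symmetric, so either open position gives the same product and regiochemistry is not an issue. The only demand is that bromination stops after one substitution.

**2 back to 1.** The O–CH3 bond is cut. Compound 1 is a commercial phloroglucinol aldehyde whose para hydroxyl is the most acidic and the only one that cannot chelate the formyl group. The forward step must alkylate that oxygen once and leave the two ortho hydroxyls alone.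

## Other disconnections considered

**Alternative 1:** The cut removes ring A altogether. C5–C6, C7–C8 and C4a–C5 are broken, leaving ring C as the bicyclic cyclobutenone A2 and the two-carbon ynol ether A3.

- Forward step: heating should open A2 to a vinylketene, which adds A3 in a regioselective [2+2] step. A second four-electron ring opening, a six-electron electrocyclisation and tautomerisation then give phenol A1.
- In favour: every ring A substituent is placed by the connectivity of the partners. No phenol has to be told from another, no halogen handle or tin reagent is needed, and the 5-OH emerges free. On regiochemical certainty this plan is better than the chosen one. Its neutral thermal conditions are also kinder to the C4–O bond than a Brønsted acid, a second point on which it is better.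
- Against: the key step creates no stereocentre, so C2 and C4 must be made on ring C by a separate sequence. A2 is a strained enol-ether enone whose ring-fusion stereocentre is made only to be destroyed, and no short preparation of it is apparent. A3 is volatile and polymerises easily. The allylic silyl ether and the prenyl group (ene reaction with the ketene) are liabilities at the temperatures needed.
- Comparison: pericyclic steps cannot scramble C2 or C4 but cannot create them either. The sequence should be roughly twice as long as the seven steps to 15.

**Alternative 2:** The cut is the single bond C4–C4a. The precursor is the aryl iodide A5, a (3S)-3-aryl-3-aryloxypropanal.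

- Forward step: CrCl2 with catalytic NiCl2. Zerovalent nickel inserts into the C–I bond, the aryl group passes to trivalent chromium and adds to the tethered aldehyde in a 6-exo-trig closure to give A4.
- In favour: chemoselectivity is very high, so the prenyl group and both silyl ethers can be present from the start and no late coupling is needed; here it is better than the chosen plan. C2 would be set by dependable chemistry (asymmetric ketone reduction, then etherification with inversion), so the absolute configuration does not rest on an unprecedented catalytic step; on risk it is better.
- Against: only one skeletal bond and one stereocentre are formed. C4 depends on 1,3-induction from C2, and the axial, trans alcohol that is needed has no clear bias in a chromium alkoxide transition state. A5 is a β-aryloxy aldehyde that can lose phenoxide by elimination. The aryl–metal bond must form at a carbon flanked by two oxygen substituents. The hexasubstituted arene with iodide, prenyl group and three different oxygens costs many steps, and chromium is used in excess.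
- Comparison: each reaction is individually more certain, but the plan is longer (probably eleven or twelve steps) and leaves the C4 configuration open. The chosen plan gives C4 a stereoelectronic basis and builds ring C from two simple arenes in one step.

**Alternative 3:** The cut is O1–C2 and C3–C4, the retron of a hetero-Diels–Alder reaction. The partners are salicylaldehyde A7 and styrene A8, with orthoformate A9 as the source of the C4 methoxy group.

- Forward step: a chiral phosphoric acid converts A7, through its acetal with A9, into a C4-methoxy o-quinone methide paired with the chiral phosphate. This adds A8 in an inverse-demand [4+2] reaction to give A6.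
- In favour: convergence and output (one ring, two skeletal bonds, two stereocentres) are equal to the chosen plan. It stands closer to established acid-catalysed cycloadditions of o-quinone methides with styrenes, which is better. The prenyl group is already in place, with no halogen and no tin, which is better for the endgame.
- Against: C4 carries a methyl ether. Exchange for hydroxyl means a further acidic solvolysis through the C4 cation, on a molecule with a prenyl group beside O1, and the C4 configuration is then set in that step and not in the key step. In A7 the prenyl group sits next to the free phenol, a pair that acid closes to a dimethylchroman, and its alkene competes with A8 for the quinone methide. A8 is an electron-rich styrene prone to cationic polymerisation, and its silyloxy group makes C2–O1 of A6 ionisable, which endangers the enantiomeric purity. The endo/exo outcome (cis or trans) is not predictable.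
- Comparison: length is equal to slightly longer (A7 needs a regioselective C-prenylation, plus the exchange). The chosen plan delivers the hydroxyl at C4 directly, trans by axial capture, and keeps the prenyl group out of the acidic step.

Key step: step 5

Remarks on the chemistry:

- Configuration check: 2S,4R places the C2 aryl group and the C4 hydroxyl on opposite faces of ring C (2,4-trans). With the aryl group equatorial the hydroxyl is axial, which is what axial capture should give. The descriptors are the same in 12, 14 and 15 because bromine, silyl and acetyl lie outside the atoms that decide priority. No structure needed correction.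
- Precursor design: O5 is carried as a tert-butyldimethylsilyl ether. An ester there was considered and set aside for three reasons. Its carbonyl sits peri to C4 and could bridge the C4 cation as a six-membered acyloxonium ion, which would deliver oxygen in the plane of ring A (cis) and scramble the acyl group. In the product it could shift to the C4 hydroxyl under base and then be expelled by the O5 phenoxide. Aryl esters can also acylate the ylide of step 4. The price is a more electron-rich ring A, which is offset by the C8 bromine, low temperature, a confined acid and a cold amine quench.
- Catalyst choice: the sense of induction of the confined acid cannot be predicted for this substrate. The route is written for whichever antipode leads to the 2S series.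

## Route

Step 1
Reactants: 1 2,4,6-trihydroxybenzaldehyde
Product: 2 2,6-dihydroxy-4-methoxybenzaldehyde
Conditions: Me2SO4 (1.0 equiv), K2CO3 (1.0 equiv), acetone, 0 °C to rt
Reagents that add atoms: dimethyl sulfate, COS(=O)(=O)OC
Why: Williamson-type O-methylation; the 4-OH is para to the formyl group, the most acidic of the three and not tied up in the hydrogen bond to C=O, so one equivalent of weak base ionises it first and the hard electrophile methylates oxygen, not carbon.

Step 2
Reactants: 2 2,6-dihydroxy-4-methoxybenzaldehyde
Product: 3 3-bromo-2,6-dihydroxy-4-methoxybenzaldehyde
Conditions: NBS (1.0 equiv), MeCN, −20 to 0 °C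
Reagents that add atoms: N-bromosuccinimide, O=C1CCC(=O)N1Br
Why: Electrophilic aromatic bromination; C3 and C5 of 2 are equivalent by symmetry, so monobromination can give only one isomer, and the first bromine lowers the reactivity enough for one equivalent at low temperature to stop there.

Step 3
Reactants: 3 3-bromo-2,6-dihydroxy-4-methoxybenzaldehyde
Product: 4 3-bromo-6-(tert-butyldimethylsilyloxy)-2-hydroxy-4-methoxybenzaldehyde
Conditions: TBSCl (1.05 equiv), imidazole (2.2 equiv), CH2Cl2, 0 °C
Reagents that add atoms: tert-butyldimethylsilyl chloride, CC(C)(C)[Si](C)(C)Cl
Why: Silyl ether formation under steric control; the 2-OH is flanked by Br and CHO and is the stronger hydrogen-bond donor to the formyl oxygen, so the bulky chlorosilane should take the open 6-OH and leave free exactly the phenol that becomes O1.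

Step 4
Reactants: 4 3-bromo-6-(tert-butyldimethylsilyloxy)-2-hydroxy-4-methoxybenzaldehyde; 5 methyltriphenylphosphonium bromide
Product: 7 3-bromo-6-(tert-butyldimethylsilyloxy)-2-hydroxy-4-methoxystyrene, via methylenetriphenylphosphorane 6 (not isolated)
Conditions: 5 (2.5 equiv), KOtBu (2.4 equiv), THF, 0 °C; then 4, 0 °C to rt; aq. NH4Cl; used at once
Reagents that add atoms: none
Why: Wittig methylenation; the first equivalent of ylide 6 is spent on the phenol and the rest converts the aldehyde, a standard access to o-vinylphenols, and the base is kept below the phosphonium salt so that no free alkoxide meets the aryl silyl ether.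

Step 5
Reactants: 7 3-bromo-6-(tert-butyldimethylsilyloxy)-2-hydroxy-4-methoxystyrene; 8 4-acetoxybenzaldehyde
Product: 12 (2S,4R)-8-bromo-5-(tert-butyldimethylsilyloxy)-4-hydroxy-7-methoxyflavan 4'-acetate, via hemiacetal 9 (not isolated), via oxocarbenium ion 10 (not isolated), via flavan-4-yl cation 11 (not isolated)
Conditions: imidodiphosphorimidate acid (two 3,3'-diaryl-BINOL units, N-triflyl; 5 mol %; the antipode that gives the 2S flavan), 8 (1.5 equiv), slow addition of 7, CHCl3/methylcyclohexane, −40 °C, no drying agent; Et3N at −40 °C
Reagents that add atoms: none
Why: Proposed new method: the closest known reaction types are the asymmetric Prins cyclisation of homoallylic alcohols with aldehydes under confined imidodiphosphorimidate acids and chiral phosphoric acid annulations of o-hydroxystyrenes, and 7 is a homoallylic alcohol whose two carbinol-side carbons belong to an arene. The acid condenses the phenol of 7 with 8 to hemiacetal 9 and ionises it, with loss of one molecule of water, to the (E)-O-aryl oxocarbenium ion 10, held as a contact ion pair inside the chiral anion. The vinyl terminus (C3) attacks C2 in a 6-endo-trig closure of ring C through a half-chair with the acetoxyphenyl group pseudo-equatorial, giving cation 11, which is delocalised into ring A (C7 methoxy para, O1 and O5 ortho). C2 is set in this C–C bond formation by the face of 10 that the confined anion leaves open, so the enantiocontrol comes from the catalyst. C4 is set when the water just released adds to 11 along the axial trajectory, syn to the axial C2–H and anti to the aryl group, which gives the 2,4-trans alcohol. The bulky 5-silyloxy group reinforces this, because a pseudo-equatorial C4–O bond would clash with it (peri strain), so kinetic and thermodynamic preferences agree even if 12 re-ionises. Chemoselectivity rests on the substrate: bromine blocks C8 and tempers ring A, the silyl ether offers no carbonyl to bridge the cation, no second alkene is present, and the acetate keeps ring B from stabilising a C2 cation so that C2–O1 does not reopen. No drying agent is used because the water of condensation is the nucleophile, and slow addition of 7 to excess 8 keeps the free styrene low so that 11 meets water before it meets a second arene or alkene.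

Step 6
Reactants: 12 (2S,4R)-8-bromo-5-(tert-butyldimethylsilyloxy)-4-hydroxy-7-methoxyflavan 4'-acetate; 13 tributyl(3-methylbut-2-enyl)stannane
Product: 14 (2S,4R)-5-(tert-butyldimethylsilyloxy)-4-hydroxy-7-methoxy-8-(3-methylbut-2-enyl)flavan 4'-acetate
Conditions: 13 (1.5 equiv), Pd(PPh3)4 (10 mol %), DMF, 90 °C, Ar
Reagents that add atoms: none
Why: Stille coupling; zerovalent palladium inserts into C8–Br, the allyl group passes from tin to palladium, and reductive elimination at the less substituted allyl terminus should give the linear prenyl group, while the neutral medium leaves acetate, silyl ether, the C4 alcohol and both stereocentres untouched.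

Step 7
Reactants: 14 (2S,4R)-5-(tert-butyldimethylsilyloxy)-4-hydroxy-7-methoxy-8-(3-methylbut-2-enyl)flavan 4'-acetate
Product: 15 (2S,4R)-4,5,4'-trihydroxy-7-methoxy-8-(3-methylbut-2-enyl)flavan
Conditions: K2CO3 (3 equiv), MeOH, 0 °C, Ar; pH 7 phosphate buffer
Reagents that add atoms: none
Why: Base-mediated methanolysis: transesterification of the aryl acetate and methoxide attack at silicon of the aryl silyl ether, both with phenoxide leaving groups; no bond to C2 or C4 is broken, so both centres are kept, and cold, brief exposure with a neutral quench avoids ionisation of the C4 alcohol.

## Compound list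

1 | 2,4,6-trihydroxybenzaldehyde | O=Cc1c(O)cc(O)cc1O | starting material
2 | 2,6-dihydroxy-4-methoxybenzaldehyde | COc1cc(O)c(C=O)c(O)c1 | intermediate
3 | 3-bromo-2,6-dihydroxy-4-methoxybenzaldehyde | COc1cc(O)c(C=O)c(O)c1Br | intermediate
4 | 3-bromo-6-(tert-butyldimethylsilyloxy)-2-hydroxy-4-methoxybenzaldehyde | COc1cc(O[Si](C)(C)C(C)(C)C)c(C=O)c(O)c1Br | intermediate
5 | methyltriphenylphosphonium bromide | C[P+](c1ccccc1)(c1ccccc1)c1ccccc1.[Br-] | starting material
6 | methylenetriphenylphosphorane | C=P(c1ccccc1)(c1ccccc1)c1ccccc1 | intermediate (not isolated)
7 | 3-bromo-6-(tert-butyldimethylsilyloxy)-2-hydroxy-4-methoxystyrene | COc1cc(O[Si](C)(C)C(C)(C)C)c(C=C)c(O)c1Br | intermediate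
8 | 4-acetoxybenzaldehyde | CC(=O)Oc1ccc(C=O)cc1 | starting material
9 | hemiacetal from the phenol of 7 and the aldehyde 8 (hemiacetal carbon undefined) | COc1cc(O[Si](C)(C)C(C)(C)C)c(C=C)c(OC(O)c2ccc(OC(C)=O)cc2)c1Br | intermediate (not isolated)
10 | O-aryl oxocarbenium ion from 9 | COc1cc(O[Si](C)(C)C(C)(C)C)c(C=C)c([O+]=Cc2ccc(OC(C)=O)cc2)c1Br | intermediate (not isolated)
11 | (2S)-8-bromo-5-(tert-butyldimethylsilyloxy)-7-methoxy-2-(4-acetoxyphenyl)chroman-4-yl cation | COc1cc(O[Si](C)(C)C(C)(C)C)c2c(c1Br)O[C@H](c1ccc(OC(C)=O)cc1)C[CH+]2 | intermediate (not isolated)
12 | (2S,4R)-8-bromo-5-(tert-butyldimethylsilyloxy)-4-hydroxy-7-methoxyflavan 4'-acetate | COc1cc(O[Si](C)(C)C(C)(C)C)c2c(c1Br)O[C@H](c1ccc(OC(C)=O)cc1)C[C@H]2O | intermediate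
13 | tributyl(3-methylbut-2-enyl)stannane | CCCC[Sn](CCCC)(CCCC)CC=C(C)C | starting material
14 | (2S,4R)-5-(tert-butyldimethylsilyloxy)-4-hydroxy-7-methoxy-8-(3-methylbut-2-enyl)flavan 4'-acetate | COc1cc(O[Si](C)(C)C(C)(C)C)c2c(c1CC=C(C)C)O[C@H](c1ccc(OC(C)=O)cc1)C[C@H]2O | intermediate
15 | (2S,4R)-4,5,4'-trihydroxy-7-methoxy-8-(3-methylbut-2-enyl)flavan | COc1cc(O)c2c(c1CC=C(C)C)O[C@H](c1ccc(O)cc1)C[C@H]2O | target

## Step count and least certain steps

Total: 7 steps. Longest linear sequence: 7 steps (1 to 15); compounds 5, 8 and 13 are bought.

**Step 5 (key step, the one step without direct precedent).**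

- What may go wrong: the O-aryl oxocarbenium ion may form too slowly from a phenol that is flanked by bromine, so that acid-promoted self-condensation of the vinylphenol or Friedel–Crafts attack of the activated aldehyde at C6 takes over. The C4 cation may lose a proton from C3 instead of taking up water. Re-ionisation of the doubly activated benzylic alcohol may feed oligomerisation. The anion may discriminate the two faces of the oxocarbenium carbon poorly.
- Fallback by known chemistry, from 4 back to 12: aldehyde 4 is condensed with the stabilised ylide 1-(4-acetoxyphenyl)-2-(triphenylphosphoranylidene)ethanone F1 (toluene, 80 °C) to give the (E)-2-hydroxychalcone F2. Its C=C bond is saturated (H2, RhCl(PPh3)3, benzene/EtOH), sparing the aryl bromide, to give the dihydrochalcone F3. Asymmetric transfer hydrogenation of the ketone (RuCl[(R,R)-TsDPEN](p-cymene), HCO2H/Et3N) should give the (R)-configured benzylic alcohol F4. Mitsunobu cyclisation (PPh3, DIAD, THF, 0 °C) closes O1–C2 with inversion to give the (2S)-flavan F5. The acetoxyphenyl group keeps this displacement on the SN2 path. Benzylic oxidation at C4 with DDQ in wet CH2Cl2 then abstracts hydride para to the methoxy group, and water should add axially to the same cation as in the key step, returning to the route at 12. Over-oxidation to the flavanone is the point to watch there.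

**Step 6.**

- What may go wrong: slow oxidative addition at a bromide flanked by two oxygens, with reduction of the C–Br bond as the competing process. Allyl transposition during transmetalation may give coupling through the tertiary terminus. The tin halide may assist thermal ionisation at C4.
- Fallback from 12 to 14: Stille coupling with allyltributylstannane (Pd(PPh3)4, toluene, 90 °C), which has no terminus ambiguity and transfers faster, should give the 8-allyl compound (2S,4R)-8-allyl-5-(tert-butyldimethylsilyloxy)-4-hydroxy-7-methoxyflavan 4'-acetate F6. Cross-metathesis with excess 2-methyl-2-butene (second-generation Grubbs catalyst RuCl2(=CHPh)(H2IMes)(PCy3), CH2Cl2, 40 °C) then builds the prenyl group and rejoins the route at 14.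

**Step 3.**

- What may go wrong: silylation at the more acidic hydroxyl next to bromine, or at both hydroxyls.
- Fallback from 2 to 4, with the order of events reversed: the symmetric diol 2 is monosilylated (TBSCl, imidazole, CH2Cl2, 0 °C; the second hydroxyl is then locked in the hydrogen bond to the formyl group) to give 6-(tert-butyldimethylsilyloxy)-2-hydroxy-4-methoxybenzaldehyde F7. Ortho-selective bromination of the free phenol (NBS, catalytic i-Pr2NH, CH2Cl2, 0 °C) then targets the position between the hydroxyl and the methoxy group; the other open position is shielded by the silyl ether. The route is rejoined at 4.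

**Step 7.**

- What may go wrong: phenoxide-assisted ionisation at C4 with methanol incorporation or epimerisation, migration of the silyl group from O5 to O4 so that an alkyl silyl ether survives, and opening of C2–O1 through the ring B phenoxide with loss of configuration at C2.
- Fallback from 14 to 15, in two near-neutral operations: the acetate is removed first by hydrazinolysis (N2H4·AcOH, DMF, rt), giving (2S,4R)-5-(tert-butyldimethylsilyloxy)-4,4'-dihydroxy-7-methoxy-8-prenylflavan F8. The silyl group, on O5 or on O4 if it has migrated, is then cleaved with acetic acid-buffered fluoride in an aprotic solvent (TBAF/AcOH, THF, 0 °C), which reaches 15 without a free phenoxide in methanol.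

**Step 1.**

- What may go wrong: alkylation of a second hydroxyl or of an ortho hydroxyl in place of the para one.
- Fallback from 1 to 2: methylation is pushed to the stage where only the chelated hydroxyl is left (Me2SO4, 2.2 equiv, K2CO3, acetone, reflux), giving 2-hydroxy-4,6-dimethoxybenzaldehyde F9. The methyl ether ortho to the formyl group is then cleaved selectively by chelation-directed demethylation (BCl3, CH2Cl2, −78 to 0 °C), which returns to the route at 2.

## Further compounds

F1 | step 5 | 1-(4-acetoxyphenyl)-2-(triphenylphosphoranylidene)ethanone | CC(=O)Oc1ccc(cc1)C(=O)C=P(c1ccccc1)(c1ccccc1)c1ccccc1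
F2 | step 5 | (E)-1-(4-acetoxyphenyl)-3-[3-bromo-6-(tert-butyldimethylsilyloxy)-2-hydroxy-4-methoxyphenyl]prop-2-en-1-one | COc1cc(O[Si](C)(C)C(C)(C)C)c(/C=C/C(=O)c2ccc(OC(C)=O)cc2)c(O)c1Br
F3 | step 5 | 1-(4-acetoxyphenyl)-3-[3-bromo-6-(tert-butyldimethylsilyloxy)-2-hydroxy-4-methoxyphenyl]propan-1-one | COc1cc(O[Si](C)(C)C(C)(C)C)c(CCC(=O)c2ccc(OC(C)=O)cc2)c(O)c1Br
F4 | step 5 | 4-[(1R)-3-[3-bromo-6-(tert-butyldimethylsilyloxy)-2-hydroxy-4-methoxyphenyl]-1-hydroxypropyl]phenyl acetate | COc1cc(O[Si](C)(C)C(C)(C)C)c(CC[C@@H](O)c2ccc(OC(C)=O)cc2)c(O)c1Br
F5 | step 5 | (2S)-8-bromo-5-(tert-butyldimethylsilyloxy)-7-methoxyflavan 4'-acetate | COc1cc(O[Si](C)(C)C(C)(C)C)c2c(c1Br)O[C@H](c1ccc(OC(C)=O)cc1)CC2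
F6 | step 6 | (2S,4R)-8-allyl-5-(tert-butyldimethylsilyloxy)-4-hydroxy-7-methoxyflavan 4'-acetate | COc1cc(O[Si](C)(C)C(C)(C)C)c2c(c1CC=C)O[C@H](c1ccc(OC(C)=O)cc1)C[C@H]2O
F7 | step 3 | 6-(tert-butyldimethylsilyloxy)-2-hydroxy-4-methoxybenzaldehyde | COc1cc(O)c(C=O)c(O[Si](C)(C)C(C)(C)C)c1
F8 | step 7 | (2S,4R)-5-(tert-butyldimethylsilyloxy)-4,4'-dihydroxy-7-methoxy-8-(3-methylbut-2-enyl)flavan | COc1cc(O[Si](C)(C)C(C)(C)C)c2c(c1CC=C(C)C)O[C@H](c1ccc(O)cc1)C[C@H]2O
F9 | step 1 | 2-hydroxy-4,6-dimethoxybenzaldehyde | COc1cc(O)c(C=O)c(OC)c1
A1 | alternative 1 | (2S,4R)-4-(tert-butyldimethylsilyloxy)-2-[4-(tert-butyldimethylsilyloxy)phenyl]-7-methoxy-8-(3-methylbut-2-enyl)chroman-5-ol | COc1cc(O)c2c(c1CC=C(C)C)O[C@H](c1ccc(O[Si](C)(C)C(C)(C)C)cc1)C[C@H]2O[Si](C)(C)C(C)(C)C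
A2 | alternative 1 | (3S,5R)-5-(tert-butyldimethylsilyloxy)-3-[4-(tert-butyldimethylsilyloxy)phenyl]-8-(3-methylbut-2-enyl)-2-oxabicyclo[4.2.0]oct-1(8)-en-7-one (C6 undefined) | O=C1C(CC=C(C)C)=C2O[C@H](c3ccc(O[Si](C)(C)C(C)(C)C)cc3)C[C@@H](O[Si](C)(C)C(C)(C)C)C12
A3 | alternative 1 | methoxyacetylene | COC#C
A4 | alternative 2 | (2S,4R)-2-[4-(tert-butyldimethylsilyloxy)phenyl]-7-methoxy-8-(3-methylbut-2-enyl)-5-(triisopropylsilyloxy)chroman-4-ol | COc1cc(O[Si](C(C)C)(C(C)C)C(C)C)c2c(c1CC=C(C)C)O[C@H](c1ccc(O[Si](C)(C)C(C)(C)C)cc1)C[C@H]2O
A5 | alternative 2 | (3S)-3-[4-(tert-butyldimethylsilyloxy)phenyl]-3-[2-iodo-5-methoxy-6-(3-methylbut-2-enyl)-3-(triisopropylsilyloxy)phenoxy]propanal | COc1cc(O[Si](C(C)C)(C(C)C)C(C)C)c(I)c(O[C@@H](CC=O)c2ccc(O[Si](C)(C)C(C)(C)C)cc2)c1CC=C(C)C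
A6 | alternative 3 | (2S,4R)-5-(tert-butyldimethylsilyloxy)-2-[4-(tert-butyldimethylsilyloxy)phenyl]-4,7-dimethoxy-8-(3-methylbut-2-enyl)chroman | COc1cc(O[Si](C)(C)C(C)(C)C)c2c(c1CC=C(C)C)O[C@H](c1ccc(O[Si](C)(C)C(C)(C)C)cc1)C[C@H]2OC
A7 | alternative 3 | 6-(tert-butyldimethylsilyloxy)-2-hydroxy-4-methoxy-3-(3-methylbut-2-enyl)benzaldehyde | COc1cc(O[Si](C)(C)C(C)(C)C)c(C=O)c(O)c1CC=C(C)C
A8 | alternative 3 | 4-(tert-butyldimethylsilyloxy)styrene | C=Cc1ccc(O[Si](C)(C)C(C)(C)C)cc1
A9 | alternative 3 | trimethyl orthoformate | COC(OC)OC
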